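A direct plan would cut (S)-linalool A1 down to dienol A2 (ozonolysis, Wittig) and arylate its alkoxide with fluoro-aldehyde A3 (SNAr). It would then extend the butenyl arm with methallyl epoxide A4 by cross-metathesis, close the pyran by RCM, and grow the lactone on the epoxide (acetic acid dianion, alkylation, selenation to A5, selenoxide elimination) before desilylation.
Weak point 1, the SNAr etherification: a tertiary alkoxide would have to attack a C–F carbon flanked by two ortho substituents, on a ring deactivated by a para silyloxy donor. Attack at the aldehyde or at silicon would compete.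
Weak point 2, the degradation of A1 followed by cross-metathesis: the trisubstituted alkene that A1 already holds would be destroyed. It would then be rebuilt from a 1,1-disubstituted and a terminal alkene, a pairing of low reactivity and weak E/Z control, next to a second vinyl group.
Weak point 3, the late lactone elaboration: four strong-base or oxidant steps would run in line on the full skeleton. The syn-elimination of A5 could also run to the exocyclic alkylidene, PhSeCl and periodate would meet an electron-rich chromene, and the base-labile C5–H would still have to survive fluoride.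

**Retrosynthetic overview**
1. Key disconnection: the C5–H bond of the butenolide ring (O1'–C2'(=O)–C3'=C4'–C5'). This ring is the keto tautomer of an aromatic 2-oxyfuran, so C5 is treated as a proton position. It is set in the last step by catalytic, stereoconvergent proton transfer (C3–H to C5–H) on the deconjugated lactone 19, used as both C3 epimers.
2. The five-membered ring is bought and carried as the achiral TIPS-oxyfuran. It acts as a linchpin: homoprenyl enters at C3 (Li–Br exchange), and the whole chromene arm enters at C5 (C5-lithiation plus allylic bromide 14, which forms C5–CH2).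
3. The arm keeps all ten carbons and both alkenes of (S)-linalool. The vinyl group becomes C3=C4: Heck makes C4–C4a, a photochemical E→Z step follows, and Pd etherification makes O1–C8a with the C2–O bond untouched. The isopropylidene gives the E-CH2OH by Riley oxidation.
4. Ring order: the five-membered O-ring is present from step 1, the pyran closes in step 7 through O1–C8a, and no ring is formed afterwards.
5. Avoided by design: no SNAr on a deactivated ring, no alkene cut and rebuilt by metathesis, and no lactone construction or selenoxide chemistry. The labile C5–H is made last and meets no reagent afterwards.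

Key step: step 12

Assumption 1: the SMILES is read as 2S (chromene C2), 5R (butenolide C5) and E (chain alkene). (S)-(+)-Linalool is taken as purchasable in high enantiomeric purity.
Assumption 2: the catalyst series in step 12 is chosen to deliver 5R; the quinidine-derived (cupreidine) and quinine-derived (cupreine) series are pseudo-enantiomers.

**Route**

Step 1
Reactants: 1 3-bromofuran-2(5H)-one
Product: 2 [(3-bromofuran-2-yl)oxy]triisopropylsilane
Conditions: TIPSOTf (1.1 equiv), Et3N, CH2Cl2, 0 °C → rt
Reagents that add atoms: triisopropylsilyl triflate CC(C)[Si](C(C)C)(C(C)C)OS(=O)(=O)C(F)(F)F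
Why: Soft enolisation and O-silylation turn the butenolide into the aromatic 2-silyloxyfuran, and the bulky TIPS group later suppresses O→C silyl migration and attack of alkyllithiums at silicon.

Step 2
Reactants: 2 [(3-bromofuran-2-yl)oxy]triisopropylsilane and 3 5-iodo-2-methylpent-2-ene
Product: 5 triisopropyl{[3-(4-methylpent-3-enyl)furan-2-yl]oxy}silane, via 3-lithio-2-(triisopropylsilyloxy)furan 4 (not isolated)
Conditions: t-BuLi (2.0 equiv), Et2O, –78 °C; then 3, DMPU, –78 → –20 °C
Reagents that add atoms: none
Why: Lithium–bromine exchange gives the 3-lithiofuran regiospecifically, and SN2 alkylation with the primary iodide places the homoprenyl chain on the future C3, a known entry to α-substituted butenolide equivalents.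

Step 3
Reactants: 6 3-bromo-5-methylphenol
Product: 7 (3-bromo-5-methylphenoxy)triisopropylsilane
Conditions: TIPSCl, imidazole, DMF, rt
Reagents that add atoms: triisopropylsilyl chloride CC(C)[Si](Cl)(C(C)C)C(C)C
Why: Standard silylation gives a base-stable phenol ether whose bulk shields both ortho positions in step 4.

Step 4
Reactants: 7 (3-bromo-5-methylphenoxy)triisopropylsilane
Product: 8 (3-bromo-4-chloro-5-methylphenoxy)triisopropylsilane
Conditions: NCS (1.05 equiv), HFIP, rt
Reagents that add atoms: N-chlorosuccinimide O=C1CCC(=O)N1Cl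
Why: Electrophilic aromatic chlorination goes para to the oxygen donor because both ortho sites are flanked by OTIPS, and it installs a C–Cl bond (future C8a) that stays inert while C–Br reacts in step 5.

Step 5
Reactants: 8 (3-bromo-4-chloro-5-methylphenoxy)triisopropylsilane and 9 (S)-linalool
Product: 10 (S,E)-1-[2-chloro-3-methyl-5-(triisopropylsilyloxy)phenyl]-3,7-dimethylocta-1,6-dien-3-ol
Conditions: Pd(OAc)2 (5 mol %), P(o-tol)3 (12 mol %), Et3N, MeCN, 85 °C
Reagents that add atoms: none
Why: In this Mizoroki–Heck reaction oxidative addition occurs at C–Br only, the aryl group adds to the terminal vinyl carbon (C4–C4a bond), β-hydride elimination can only give the E-styrene because the carbinol carbon has no hydrogen, and the stereocentre and the trisubstituted alkene are untouched.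

Step 6
Reactants: 10 (S,E)-aryl dienol
Product: 11 (S,Z)-1-[2-chloro-3-methyl-5-(triisopropylsilyloxy)phenyl]-3,7-dimethylocta-1,6-dien-3-ol
Conditions: fac-Ir(ppy)3 (1 mol %), MeCN, blue LED (450 nm), rt
Reagents that add atoms: none
Why: In this contra-thermodynamic E→Z isomerisation by triplet energy transfer the planar E-styrene is sensitised, while the Z-isomer, twisted out of conjugation by the ortho chlorine and the tertiary carbinol, is not and accumulates, and no bond to the stereocentre is involved.

Step 7
Reactants: 11 (S,Z)-aryl dienol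
Product: 12 (S)-{[2,8-dimethyl-2-(4-methylpent-3-enyl)-2H-chromen-6-yl]oxy}triisopropylsilane
Conditions: Pd(OAc)2 (5 mol %), 2-(di-tert-butylphosphino)-1,1'-binaphthyl (7 mol %), Cs2CO3, toluene, 80 °C, dark
Reagents that add atoms: none
Why: Palladium-catalysed intramolecular aryl etherification (Buchwald–Hartwig-type C–O coupling) of a tertiary alkoxide, which has no β-hydrogen, closes the six-membered pyran through O1–C8a, and the C2–O bond is never broken, so 2S is retained.

Step 8
Reactants: 12 (S)-chromene
Product: 13 (E)-5-[(S)-2,8-dimethyl-6-(triisopropylsilyloxy)-2H-chromen-2-yl]-2-methylpent-2-en-1-ol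
Conditions: SeO2 (0.3 equiv), t-BuOOH (2 equiv), salicylic acid (10 mol %), CH2Cl2, 0 °C → rt, dark
Reagents that add atoms: selenium dioxide O=[Se]=O; tert-butyl hydroperoxide CC(C)(C)OO
Why: The Riley oxidation (ene reaction, then [2,3]-sigmatropic shift) attacks the E-methyl group of the isopropylidene unit, which fixes the E geometry of the chain alkene, and the chromene C3=C4 alkene has no allylic hydrogen.

Step 9
Reactants: 13 allylic alcohol
Product: 14 (S)-({2-[(E)-5-bromo-4-methylpent-3-enyl]-2,8-dimethyl-2H-chromen-6-yl}oxy)triisopropylsilane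
Conditions: CBr4, PPh3, CH2Cl2, –20 → 0 °C, dark
Reagents that add atoms: carbon tetrabromide BrC(Br)(Br)Br
Why: The Appel reaction is an SN2 displacement at the primary allylic carbon under neutral conditions and keeps the alkene geometry.

Step 10
Reactants: 5 triisopropyl{[3-(4-methylpent-3-enyl)furan-2-yl]oxy}silane and 14 allylic bromide
Product: 16 {[5-{(E)-5-[(S)-2,8-dimethyl-6-(triisopropylsilyloxy)-2H-chromen-2-yl]-2-methylpent-2-enyl}-3-(4-methylpent-3-enyl)furan-2-yl]oxy}triisopropylsilane, via 5-lithio-3-(4-methylpent-3-enyl)-2-(triisopropylsilyloxy)furan 15 (not isolated)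
Conditions: 5, s-BuLi (1.1 equiv), TMEDA, THF, –78 → 0 °C; then 14, –78 → 0 °C, dark
Reagents that add atoms: none
Why: α-Lithiation at the only free furan α-position (C5), known for 3-alkyl-2-TIPSO-furans, followed by SN2 alkylation with the primary allylic bromide forms the C5–CH2 bond and joins both halves on an achiral aromatic ring.

Step 11
Reactants: 16 bis-silyl furan
Product: 19 (3RS)-5-{(E)-5-[(S)-6-hydroxy-2,8-dimethyl-2H-chromen-2-yl]-2-methylpent-2-enyl}-3-(4-methylpent-3-enyl)furan-2(3H)-one, via the aryl-TIPS furan-2-olate 17 (not isolated), via the aryl-TIPS deconjugated lactone 18 (not isolated)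
Conditions: TBAF/AcOH (1:2, 2.5 equiv fluoride), THF, –78 → –20 °C, dark
Reagents that add atoms: none
Why: Fluoride cleaves the ketene-acetal-type furyl O–Si bond first, because the delocalised furan-2-olate is a better leaving group than the electron-rich phenolate, the olate 17 is protonated at once by the acetic acid present under kinetic control at C3 (α), as is usual for dienolates, and on warming the aryl O–Si bond of 18 is cleaved as well, which gives the deconjugated lactone 19 as an inconsequential mixture of C3 epimers.

Step 12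
Reactants: 19 deconjugated lactone (both C3 epimers)
Product: 21 tuberatolide B, via the free-phenol furan-2-olate 20 (not isolated)
Conditions: cupreidine or cupreine 9-O-aryl ether (6'-OH cinchona catalyst, 10 mol %, the pseudo-enantiomer that delivers the (5R)-butenolide), CH2Cl2, –20 °C, dark
Reagents that add atoms: none
Why: The quinuclidine nitrogen removes the acidic C3–H of either epimer of 19, so both converge on the same planar, aromatic furan-2-olate 20, held as a hydrogen-bonded ion pair by the 6'-OH and the quinuclidinium N–H; the ammonium then returns the proton to one face of C5 (γ), which moves the alkene from C4=C5 to C3=C4 and is rate- and stereo-determining. The closest known reaction is the cinchona-catalysed proton-transfer isomerisation of mono- and disubstituted β,γ-butenolides to γ-stereogenic α,β-butenolides. No ring is closed in this step. C5 is controlled by the catalyst alone, since C2 lies six bonds away and cannot interfere, and the C3 centre is erased. The step needs γ- over α-reprotonation, which is secured because α-reprotonation only regenerates 19 and is reversible, whereas the conjugated, more substituted alkene of 21 is the thermodynamic sink whose C5–H a tertiary amine removes far more slowly at –20 °C. The hydroquinone mono-ether OH is a much weaker acid than the quinuclidinium ion and should not act as a competing achiral proton source.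

**Compound list**
1 | 3-bromofuran-2(5H)-one | O=C1OCC=C1Br | starting material
2 | [(3-bromofuran-2-yl)oxy]triisopropylsilane | Brc1ccoc1O[Si](C(C)C)(C(C)C)C(C)C | intermediate
3 | 5-iodo-2-methylpent-2-ene | CC(C)=CCCI | starting material
4 | 3-lithio-2-(triisopropylsilyloxy)furan | [Li]c1ccoc1O[Si](C(C)C)(C(C)C)C(C)C | intermediate
5 | triisopropyl{[3-(4-methylpent-3-enyl)furan-2-yl]oxy}silane | CC(C)=CCCc1ccoc1O[Si](C(C)C)(C(C)C)C(C)C | intermediate
6 | 3-bromo-5-methylphenol | Cc1cc(O)cc(Br)c1 | starting material
7 | (3-bromo-5-methylphenoxy)triisopropylsilane | Cc1cc(O[Si](C(C)C)(C(C)C)C(C)C)cc(Br)c1 | intermediate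
8 | (3-bromo-4-chloro-5-methylphenoxy)triisopropylsilane | Cc1cc(O[Si](C(C)C)(C(C)C)C(C)C)cc(Br)c1Cl | intermediate
9 | (S)-linalool | C=C[C@@](C)(O)CCC=C(C)C | starting material
10 | (S,E)-1-[2-chloro-3-methyl-5-(triisopropylsilyloxy)phenyl]-3,7-dimethylocta-1,6-dien-3-ol | CC(C)=CCC[C@](C)(O)/C=C/c1cc(O[Si](C(C)C)(C(C)C)C(C)C)cc(C)c1Cl | intermediate
11 | (S,Z)-1-[2-chloro-3-methyl-5-(triisopropylsilyloxy)phenyl]-3,7-dimethylocta-1,6-dien-3-ol | CC(C)=CCC[C@](C)(O)/C=C\c1cc(O[Si](C(C)C)(C(C)C)C(C)C)cc(C)c1Cl | intermediate
12 | (S)-{[2,8-dimethyl-2-(4-methylpent-3-enyl)-2H-chromen-6-yl]oxy}triisopropylsilane | CC(C)=CCC[C@@]1(C)C=Cc2cc(O[Si](C(C)C)(C(C)C)C(C)C)cc(C)c2O1 | intermediate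
13 | (E)-5-[(S)-2,8-dimethyl-6-(triisopropylsilyloxy)-2H-chromen-2-yl]-2-methylpent-2-en-1-ol | OC/C(C)=C/CC[C@@]1(C)C=Cc2cc(O[Si](C(C)C)(C(C)C)C(C)C)cc(C)c2O1 | intermediate
14 | (S)-({2-[(E)-5-bromo-4-methylpent-3-enyl]-2,8-dimethyl-2H-chromen-6-yl}oxy)triisopropylsilane | BrC/C(C)=C/CC[C@@]1(C)C=Cc2cc(O[Si](C(C)C)(C(C)C)C(C)C)cc(C)c2O1 | intermediate
15 | 5-lithio-3-(4-methylpent-3-enyl)-2-(triisopropylsilyloxy)furan | CC(C)=CCCc1cc([Li])oc1O[Si](C(C)C)(C(C)C)C(C)C | intermediate
16 | bis-TIPS 3,5-dialkyl-2-oxyfuran (full carbon skeleton, 2S, E) | CC(C)=CCCc1cc(C/C(C)=C/CC[C@@]2(C)C=Cc3cc(O[Si](C(C)C)(C(C)C)C(C)C)cc(C)c3O2)oc1O[Si](C(C)C)(C(C)C)C(C)C | intermediate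
17 | 5-{(E)-5-[(S)-2,8-dimethyl-6-(triisopropylsilyloxy)-2H-chromen-2-yl]-2-methylpent-2-enyl}-3-(4-methylpent-3-enyl)furan-2-olate (aryl TIPS ether still in place) | CC(C)=CCCc1cc(C/C(C)=C/CC[C@@]2(C)C=Cc3cc(O[Si](C(C)C)(C(C)C)C(C)C)cc(C)c3O2)oc1[O-] | intermediate
18 | (3RS)-5-{(E)-5-[(S)-2,8-dimethyl-6-(triisopropylsilyloxy)-2H-chromen-2-yl]-2-methylpent-2-enyl}-3-(4-methylpent-3-enyl)furan-2(3H)-one | CC(C)=CCCC1C=C(C/C(C)=C/CC[C@@]2(C)C=Cc3cc(O[Si](C(C)C)(C(C)C)C(C)C)cc(C)c3O2)OC1=O | intermediate
19 | (3RS)-5-{(E)-5-[(S)-6-hydroxy-2,8-dimethyl-2H-chromen-2-yl]-2-methylpent-2-enyl}-3-(4-methylpent-3-enyl)furan-2(3H)-one | CC(C)=CCCC1C=C(C/C(C)=C/CC[C@@]2(C)C=Cc3cc(O)cc(C)c3O2)OC1=O | intermediate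
20 | 5-{(E)-5-[(S)-6-hydroxy-2,8-dimethyl-2H-chromen-2-yl]-2-methylpent-2-enyl}-3-(4-methylpent-3-enyl)furan-2-olate (free phenol; ion pair with the protonated catalyst) | CC(C)=CCCc1cc(C/C(C)=C/CC[C@@]2(C)C=Cc3cc(O)cc(C)c3O2)oc1[O-] | intermediate
21 | tuberatolide B (2S,5R,E) | CC(C)=CCCC1=C[C@@H](C/C(C)=C/CC[C@@]2(C)C=Cc3cc(O)cc(C)c3O2)OC1=O | target

**Step count**
- Total: 12 steps.
- Longest linear sequence: 10 steps (6 → 21, steps 3–12).

**Steps most likely to fail**

1. Step 12. The facial selectivity of the γ-protonation may be poor with the hindered tertiary C3–H and the long γ-chain, or the configuration may erode through slow re-deprotonation of the product. The fallback sets C5 by ketone reduction instead of protonation; it sets out from 16 and returns at 21. Dimethyldioxirane (1 equiv, –78 °C) oxidises only the very electron-rich silyloxyfuran, with silyl migration, to the triisopropylsilyl (2Z,6E)-4-oxo-dienoate F1. Corey–Bakshi–Shibata reduction with (S)-Me-CBS and catecholborane treats the alkenyl arm as the large group and gives the (4R)-hydroxy dienoate F2. Et3N·3HF then removes both silyl groups, and the Z-γ-hydroxy acid lactonises to 21.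

2. Step 11. Protonation may leak to C5, or acetate may equilibrate the deconjugated lactone while the slower aryl desilylation runs, so that conjugated lactone with no control at C5 is formed before the catalyst is present. The fallback gives up the kinetic protonation; it sets out from 16 and returns at 21. Et3N·3HF followed by catalytic Et3N gives the thermodynamic butenolide as 21 together with its C5 epimer, 5-epi-tuberatolide B F3. The two are separated on a chiral stationary phase. F3 is re-aromatised with TIPSOTf/Et3N to the furan 16 and recycled, so no material is lost to the wrong configuration.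

3. Step 7. The allylic palladium alkoxide may fragment (β-carbon elimination), or Z→E back-isomerisation may outrun C–O reductive elimination at the hindered aryl palladium centre. The fallback closes the ring on a saturated tether and restores the alkene afterwards; it sets out from 8 and 9 and returns at 12. 9-BBN hydroborates only the vinyl group of 9 to give the B-alkyl-9-BBN adduct F4. Suzuki–Miyaura coupling at the C–Br bond of 8 gives the saturated tertiary alcohol F5. The well-precedented palladium-catalysed etherification to 2,2-dialkylchromans gives chroman F6. DDQ dehydrogenation (hydride abstraction at C4, assisted by O1) gives 12.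

**Further compounds**
F1 | step 12 | triisopropylsilyl (2Z,6E)-9-[(S)-2,8-dimethyl-6-(triisopropylsilyloxy)-2H-chromen-2-yl]-6-methyl-2-(4-methylpent-3-enyl)-4-oxonona-2,6-dienoate | CC(C)=CCC/C(=C/C(=O)C/C(C)=C/CC[C@@]1(C)C=Cc2cc(O[Si](C(C)C)(C(C)C)C(C)C)cc(C)c2O1)C(=O)O[Si](C(C)C)(C(C)C)C(C)C
F2 | step 12 | triisopropylsilyl (2Z,4R,6E)-9-[(S)-2,8-dimethyl-6-(triisopropylsilyloxy)-2H-chromen-2-yl]-4-hydroxy-6-methyl-2-(4-methylpent-3-enyl)nona-2,6-dienoate | CC(C)=CCC/C(=C/[C@H](O)C/C(C)=C/CC[C@@]1(C)C=Cc2cc(O[Si](C(C)C)(C(C)C)C(C)C)cc(C)c2O1)C(=O)O[Si](C(C)C)(C(C)C)C(C)C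
F3 | step 11 | 5-epi-tuberatolide B (2S,5S,E) | CC(C)=CCCC1=C[C@H](C/C(C)=C/CC[C@@]2(C)C=Cc3cc(O)cc(C)c3O2)OC1=O
F4 | step 7 | B-alkyl-9-BBN adduct of 9 at the vinyl group (carbinol configuration unchanged) | CC(C)=CCC[C@](C)(O)CCB1C2CCCC1CCC2
F5 | step 7 | (S)-1-[2-chloro-3-methyl-5-(triisopropylsilyloxy)phenyl]-3,7-dimethyloct-6-en-3-ol | CC(C)=CCC[C@](C)(O)CCc1cc(O[Si](C(C)C)(C(C)C)C(C)C)cc(C)c1Cl
F6 | step 7 | (S)-{[2,8-dimethyl-2-(4-methylpent-3-enyl)chroman-6-yl]oxy}triisopropylsilane | CC(C)=CCC[C@@]1(C)CCc2cc(O[Si](C(C)C)(C(C)C)C(C)C)cc(C)c2O1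
A1 | direct plan | (S)-linalool | C=C[C@@](C)(O)CCC=C(C)C
A2 | direct plan | (S)-3-methylhepta-1,6-dien-3-ol | C=C[C@@](C)(O)CCC=C
A3 | direct plan | 2-fluoro-3-methyl-5-(triisopropylsilyloxy)benzaldehyde | Cc1cc(O[Si](C(C)C)(C(C)C)C(C)C)cc(C=O)c1F
A4 | direct plan | (R)-2-(2-methylallyl)oxirane | C=C(C)C[C@@H]1CO1
A5 | direct plan | α-phenylselanyl-α-(4-methylpent-3-enyl) γ-lactone carrying the TIPS-protected chromene arm | O=C1C(CCC=C(C)C)([Se]c2ccccc2)C[C@@H](C/C(C)=C/CC[C@@]2(C)C=Cc3cc(O[Si](C(C)C)(C(C)C)C(C)C)cc(C)c3O2)O1
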